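X.D, together with its crystals Q, is what you collect from this run, so watch how much of the dissolved X reaches it.

Z 0.20 M; D 3.00 equiv; time 30 s

    2 X → X2 (k1 = 0.113 /M/s)
    Q ⇌ X.D, rate k2*(cs2 - [X.D]) while solid is left; crystals form when [X.D] > cs2 (cs2 = 27 mM, k2 = 0.784 /s)
    D ⇌ E (K3 = 0.26, k3 = 0.721 /s)
    2 D → D2 (k4 = 0.0183 /M/s)
    Z ⇌ X, rate k5*(cs5 - [X]) while solid is left; crystals form when [X] > cs5 (cs5 = 0.092 M, k5 = 2.92 /s)
    X + D → X.D (k6 = 0.107 /M/s)

- a species is counted by the Z in it: one X2 counts as two
- amounts and yields of X.D count Q too
- a doubled species enters its step squared and goes two at a time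
- given per volume of solution although it is solid: Z, Q
- at the start none of Z is in solution
- X means what is dissolved; the solid is not counted in it
- run time (flask): 30 s

- amount of X.D and Q together at 30 s, in percent of the Z charged
- concentration of X in solution at 30 s, in percent of saturation

On the fastest rungs, D and E relax with a half-life of 0.198 s, and Z fills the solution with a half-life of 0.237 s. Both are shorter than the 11 s half-life of X by coupling with D as charged. So free D first relaxes to 0.476 M, and X comes up near its solubility. Slower still, X pairs with a first half-life of 48.1 s, and D with one of 57.4 s.

Carry the coupling share: the rate of X going to X.D over that rate plus the rate of X going to X2, X at solubility. It is a selectivity written as a fraction.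

Round one, D held at its starting value:

coupling 0.00469 M/s, pairing 0.00191 M/s, share 71.0 %

Over 30 s, these use 99.0 % of Z, and dissolved X holds 46.0 % more, 145 % in total, so in this reckoning solid Z ends before the run does, and D falls meanwhile.

Round two, D put back at mid-run, after coupling and its own pairing:

D 0.322 M, coupling 0.00317 M/s, share 62.3 %

My answers, with X reckoned at solubility in the rates for the whole 30 s and the unused Z standing as X: y 47.5 %, sat 51.8 %.

The forecast gives 49 % and 60 %, holding that “coupling and dimerisation use up the solid at around 20 s”.

The simulation gives 48.6 % and 60.4 %.

In this flask, X.D and Q make 67.3 % of those plus X2 at 30.0 s, above round two and below round one. In the neighbour read early, at 8.0 s, solid Z still stands at 31.9 %, X at 45.0 % and D at 67.4 % of its charge, and the same ratio is 70.3 %, beside the 71.0 % of round one. This flask is still moving at 30.0 s, with 27.8 % of the Z standing as X. By 300 s, X is down to 0.339 %, X2 is up to 28.9 %, and X.D and Q reach 70.8 %.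

The constants were chosen freely; the rest is arithmetic.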